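Read the plateau before anything else: a target that has levelled off is a number a set-up can be held against.

| setting | Sunday's | Tuesday's | Monday's | winter | summer | noon |
|---|---|---|---|---|---|---|
| substrate | 20 mM | 28 mM | 44 mM | 20 mM | 20 mM | 20 mM |
| remark | run made earlier | run made earlier | run made earlier | a single well-mixed tank run continuously and read at steady state, 40 min in it on average | a closed flask charged with all of it at once and left for 40 min | one stirred flow tank at steady state, fed with the mixture as stated, mean residence time 120 min |
| time |  |  |  |  | 40 min |  |

- Sunday's (time / min: target / %, substrate / %): 6.00: 19.8, 13.9; 12.0: 17.6, 3.0; 20.0: 18.2, 0.4; 25.0: 17.1, 0.2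
- Tuesday's (time / min: target / %, substrate / %): 3.00: 14.8, 34.4; 8.00: 19.6, 6.7; 15.0: 16.7, 0.3; 25.0: 16.0, 0.5
- Monday's (time / min: target / %, substrate / %): 6.00: 18.6, 12.6; 12.0: 16.8, 2.4; 20.0: 15.4, 0.3; 25.0: 15.0, 0.1

(each reading ± 0.5 percentage points)

- the stated concentrations are those of everything mixed, before any reaction; amounts are the same in each set-up
- the earlier runs were made in a closed, stirred flask

* the set-up with the highest amount of target at the outlet or at the end, in percent of the substrate put in ("none" if the first two lie within 2 percentage points) (winter / summer / noon / none)
* amount of target at the outlet or at the end, in percent of the substrate put in, winter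
* amount of target at the outlet or at the end, in percent of the substrate put in, summer
* amount of target at the outlet or at the end, in percent of the substrate put in, noon

What can Sunday's run give summer? Its last two target readings average 17.6%. Call this the plateau yield: the target standing after its peak, in percent of the substrate charged, read with the scatter of the readings.

Does summer reach it? Sunday's first substrate reading gives a first-order constant of 0.329 /min. The mean lifetime, 3.04 min, is far shorter than summer's 40 min. The charge is also Sunday's 20 mM, so the plateau yield is my summer estimate.

And the noon tank, which is no closed flask? A steady balance of first-order loss in a stirred tank leaves one part in one plus the constant times the residence time, so I reckon that 2.47% of the substrate stays unconverted. The plateau yield on the converted part gives 17.2% for noon.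

Where is that weak? It carries a closed-flask plateau into a tank, yet Monday's plateau at 44 mM reads only 15.2%. The plateau therefore moves with concentration, and the noon tank runs at low substrate, so my noon figure may stand low.

The forecast gives 17.9% for winter, 17.3% for summer and 17.6% for noon, with best none. Its grounds: “A plateau that falls with concentration suggests a reversible second-order loss of target”. Its noon figure is higher than mine.

The simulation gives 18.2% for winter, 17.0% for summer and 19.3% for noon. Noon leads winter by 1.1 percentage points, inside the margin of 2 points, so best is none, as forecast.

    substrate → intermediate (k = 0.00340 /s)
    substrate → side product (k = 9.20 × 10⁻⁴ /s)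
    target ⇌ isomer of the product (K = 2.70, k = 0.00650 /s)
    intermediate → target (k = 0.00960 /s)
    2 substrate → homo dimer (k = 0.0260 /M/s)
    substrate ⇌ dormant form (K = 6.10, k = 8.00 × 10⁻⁴ /s)

In summer at 40.0 min, target 17.0% stands beside isomer of the product 45.6%, and the half-life of target by the forward step to that isomer alone, 1.8 min, is short against 40 min. That step is the main reason for the low target: struck out both ways, summer gives 62.6% instead of 17.0%. For summer the plateau yield gave 17.6%, a reading with its scatter, and the flask holds 17.0%.

For the summer flask left until 1.0 h, the plateau yield says 17.6%; the computed target is 17.3%.

The readings stem from a simulated flask with constants of no real substance, noise included.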